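**Strategy.** Everything rests on cutting ring B (C5–C6–C7–C8–C9–C10, labdane numbering) at C9: the six-membered ring is made from a ring-A-fused cyclopentanone by one-carbon ring expansion. In one flask, a dibromomethane-derived carbenoid inserts C9 between the C8 carbonyl and the quaternary C10, the resulting C8–C9 lithium enolate is formed regiospecifically and is alkylated by the chiral-pool C11–C15 iodide on the face opposite the axial C10 methyl. The step exploits the C8 methylidene carbon (as ketone) flanked by C9, whose side chain is anti to C20. The precursor is a trans-fused 6-hydroxy-4,4,7a-trimethylhydrindan-1-one, built from 2-methylcyclopentenone by asymmetric conjugate addition–allylation, Wacker oxidation and Conia-ene closure.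

Key step: step 7

Remark: the SMILES is read as a 9-epi-ent-labdane, (2S,5R,9S,10R,13S): trans ring fusion, C9 chain anti to the C10 methyl (axial), C2 ester syn to it (axial); monomethyl (R)-3-methylglutarate 1 is taken as commercially available.

Step 1
Reactants: 1 (R)-5-methoxy-3-methyl-5-oxopentanoic acid (monomethyl (R)-3-methylglutarate)
Product: 3 (S)-4-methyltetrahydro-2H-pyran-2-one, via lithium (S)-5-hydroxy-3-methylpentanoate 2 (not isolated)
Conditions: LiOH·H2O (1.0 equiv), MeOH, then evaporation; LiBH4, THF, 65 °C; then 2 M HCl, rt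
Reagents that add atoms: none
Why: LiBH4 should reduce the methyl ester but not the lithium carboxylate, and acidification lactonises the δ-hydroxy acid (chemoselective borohydride reduction, lactonisation), so the carboxyl that becomes C15 is kept and the future C13 stereocentre is untouched.

Step 2
Reactants: 3 (S)-4-methyltetrahydro-2H-pyran-2-one
Product: 5 methyl (R)-5-iodo-3-methylpentanoate, via trimethylsilyl (R)-5-iodo-3-methylpentanoate 4 (not isolated)
Conditions: Me3SiI, CH2Cl2, 40 °C; then MeOH, rt
Reagents that add atoms: iodotrimethylsilane (C[Si](C)(C)I); methanol (CO)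
Why: O-silylation of the lactone lets iodide open the ring by SN2 at the O–CH2 carbon and methanolysis of the silyl ester gives the ω-iodo methyl ester (lactone cleavage with iodotrimethylsilane), with the remote stereocentre unaffected.

Step 3
Reactants: 6 2-methylcyclopent-2-en-1-one; 7 isopropenylmagnesium bromide; 8 allyl iodide
Product: 10 (2R,3R)-2-allyl-2-methyl-3-(prop-1-en-2-yl)cyclopentan-1-one, via magnesium enolate 9 (not isolated)
Conditions: CuBr·SMe2 (5 mol%), 1-[2-(dicyclohexylphosphino)ferrocenyl]ethyldiphenylphosphine (rev-Josiphos, 6 mol%; the ligand enantiomer that gives the 3R adduct is used), t-BuOMe, −78 °C; then 8, DMPU, −78 → 0 °C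
Reagents that add atoms: none
Why: Copper-catalysed asymmetric conjugate addition of a Grignard reagent to 2-methylcyclopentenone with in situ enolate alkylation should set C5 (3R) under ligand control, and allyl iodide should enter the enolate anti to the isopropenyl group, fixing the quaternary C10 (2R) and the later trans ring fusion.

Step 4
Reactants: 10 (2R,3R)-2-allyl-2-methyl-3-(prop-1-en-2-yl)cyclopentan-1-one
Product: 11 (2R,3R)-2-methyl-2-(2-oxopropyl)-3-(prop-1-en-2-yl)cyclopentan-1-one
Conditions: PdCl2 (10 mol%), CuCl (1 equiv), O2 (1 atm), DMF/H2O 7:1, rt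
Reagents that add atoms: water (O)
Why: Wacker oxidation should convert only the monosubstituted allyl alkene into the methyl ketone (C2 carbonyl, C3 methyl), the 1,1-disubstituted isopropenyl group being inert under these conditions.

Step 5
Reactants: 11 (2R,3R)-2-methyl-2-(2-oxopropyl)-3-(prop-1-en-2-yl)cyclopentan-1-one
Product: 12 (3aR,7aR)-4,4,7a-trimethylhexahydro-1H-indene-1,6(2H)-dione (trans-fused)
Conditions: degassed decalin (0.05 M), sealed tube, 300 °C
Reagents that add atoms: none
Why: In a thermal Conia-ene reaction the enol of the methyl ketone should add through C3 to the internal carbon of the isopropenyl group while its hydrogen goes to the terminal CH2, closing ring A at the C3–C4 bond and creating the gem-dimethyl carbon without touching C5 or C10 (the same enol–ene event that turns dihydrocarvone into camphor).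

Step 6
Reactants: 12 (3aR,7aR)-4,4,7a-trimethylhexahydro-1H-indene-1,6(2H)-dione
Product: 13 (3aR,6S,7aR)-6-hydroxy-4,4,7a-trimethyloctahydro-1H-inden-1-one
Conditions: LiBH(s-Bu)3 (1.05 equiv), THF, −78 °C; then aq. NH4Cl
Reagents that add atoms: none
Why: The bulky hydride should reduce the unhindered cyclohexanone in preference to the α-quaternary cyclopentanone and attack equatorially, away from the two syn-axial methyls, giving the axial C2 alcohol cis to the C10 methyl (chemoselective and diastereoselective ketone reduction).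

Step 7
Reactants: 13 (3aR,6S,7aR)-6-hydroxy-4,4,7a-trimethyloctahydro-1H-inden-1-one; 14 dibromomethane; 5 methyl (R)-5-iodo-3-methylpentanoate
Product: 17 methyl (3S)-5-[(1R,4aR,7S,8aR)-7-hydroxy-5,5,8a-trimethyl-2-oxodecahydronaphthalen-1-yl]-3-methylpentanoate, via dibromomethyl carbinolate 15 (not isolated), via lithium enolate 16 (not isolated)
Conditions: 14 (1.3 equiv), lithium 2,2,6,6-tetramethylpiperidide (2.4 equiv), THF, −78 °C; n-BuLi (1.3 equiv), −95 → 0 °C; then 5 (3 equiv), HMPA, −40 → 0 °C; aq. NH4Cl
Reagents that add atoms: none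
Why: LiCHBr2 (from 14 and the amide base) adds to the C8 ketone of 13 to give carbinolate 15; Br–Li exchange with n-BuLi then generates a β-oxido carbenoid in which the quaternary C10 migrates from C8 to the carbenoid carbon with loss of LiBr, so ring B arises from the cyclopentanone by one-carbon ring expansion (five- to six-membered, new atom C9) and appears only as the C8–C9 lithium enolate 16. The closest known reaction is the β-oxido carbenoid ring enlargement of cyclic ketones with dibromomethyllithium, here coupled with alkylation of the regiodefined lithium enolate by a primary iodide. No ring is closed in the usual sense: ring B is formed by the 1,2-alkyl shift, and both C8 epimers of 15 converge on the same planar enolate. The only new stereocentre, C9, is set in the alkylation, where the iodide should attack C9 axially on the face opposite the axial C10 methyl and so place the C9–C11 bond anti to C20. The step needs migration of C10 rather than C7, which the electron-rich fully substituted carbon should secure because the more substituted carbon migrates preferentially in this carbenoid shift, and it needs C-alkylation at C9 without enolate equilibration, which HMPA, excess iodide and low temperature should favour while the hindered axial C2 alkoxide stays unalkylated.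

Step 8
Reactants: 17 methyl (3S)-5-[(1R,4aR,7S,8aR)-7-hydroxy-5,5,8a-trimethyl-2-oxodecahydronaphthalen-1-yl]-3-methylpentanoate; 14 dibromomethane
Product: 18 methyl (3S)-5-[(1S,4aR,7S,8aR)-7-hydroxy-5,5,8a-trimethyl-2-methylidenedecahydronaphthalen-1-yl]-3-methylpentanoate
Conditions: Zn, 14, TiCl4 (reagent pre-formed in THF and aged at 5 °C), CH2Cl2, 0 °C → rt
Reagents that add atoms: none
Why: The non-basic zinc–titanium methylene reagent (Lombardo methylenation) should convert the hindered C8 ketone into the exocyclic methylidene without epimerising the adjacent axial C9 centre, and it tolerates the ester and the free hydroxyl.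

Step 9
Reactants: 18 methyl (3S)-5-[(1S,4aR,7S,8aR)-7-hydroxy-5,5,8a-trimethyl-2-methylidenedecahydronaphthalen-1-yl]-3-methylpentanoate; 19 3-methylbutanoyl chloride
Product: 20 methyl (3S)-3-methyl-5-[(1S,4aR,7S,8aR)-5,5,8a-trimethyl-2-methylidene-7-(3-methylbutanoyloxy)decahydronaphthalen-1-yl]pentanoate
Conditions: 19 (3 equiv), DMAP, pyridine, CH2Cl2, 0 → 40 °C
Reagents that add atoms: none
Why: DMAP-catalysed acylation with the acid chloride should esterify the hindered axial C2 hydroxyl with retention, the only free hydroxyl in the molecule.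

Step 10
Reactants: 20 methyl (3S)-3-methyl-5-[(1S,4aR,7S,8aR)-5,5,8a-trimethyl-2-methylidene-7-(3-methylbutanoyloxy)decahydronaphthalen-1-yl]pentanoate
Product: 21 (3S)-3-methyl-5-[(1S,4aR,7S,8aR)-5,5,8a-trimethyl-2-methylidene-7-(3-methylbutanoyloxy)decahydronaphthalen-1-yl]pentanoic acid
Conditions: Me3SnOH (5 equiv), ClCH2CH2Cl, 80 °C; then 5% aq. HCl
Reagents that add atoms: trimethyltin hydroxide (C[Sn](C)(C)O)
Why: Trimethyltin hydroxide should cleave the unhindered primary-chain methyl ester under neutral conditions while the isovalerate, shielded by two syn-axial methyls, and the acid-sensitive exocyclic alkene are left intact (chemoselective ester hydrolysis).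

**Compound list**

1 | (R)-5-methoxy-3-methyl-5-oxopentanoic acid (monomethyl (R)-3-methylglutarate) | OC(=O)C[C@@H](C)CC(=O)OC | starting material
2 | lithium (S)-5-hydroxy-3-methylpentanoate | [Li+].[O-]C(=O)C[C@@H](C)CCO | intermediate
3 | (S)-4-methyltetrahydro-2H-pyran-2-one | O=C1C[C@@H](C)CCO1 | intermediate
4 | trimethylsilyl (R)-5-iodo-3-methylpentanoate | C[Si](C)(C)OC(=O)C[C@@H](C)CCI | intermediate
5 | methyl (R)-5-iodo-3-methylpentanoate | COC(=O)C[C@@H](C)CCI | intermediate
6 | 2-methylcyclopent-2-en-1-one | CC1=CCCC1=O | starting material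
7 | isopropenylmagnesium bromide | CC(=C)[Mg]Br | starting material
8 | allyl iodide (3-iodoprop-1-ene) | C=CCI | starting material
9 | bromomagnesium (R)-2-methyl-3-(prop-1-en-2-yl)cyclopent-1-en-1-olate | Br[Mg]OC1=C(C)[C@@H](C(C)=C)CC1 | intermediate
10 | (2R,3R)-2-allyl-2-methyl-3-(prop-1-en-2-yl)cyclopentan-1-one (allyl trans to isopropenyl) | O=C1CC[C@H](C(C)=C)[C@@]1(C)CC=C | intermediate
11 | (2R,3R)-2-methyl-2-(2-oxopropyl)-3-(prop-1-en-2-yl)cyclopentan-1-one | O=C1CC[C@H](C(C)=C)[C@@]1(C)CC(C)=O | intermediate
12 | (3aR,7aR)-4,4,7a-trimethylhexahydro-1H-indene-1,6(2H)-dione (trans-fused) | O=C1CC[C@@H]2C(C)(C)CC(=O)C[C@@]12C | intermediate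
13 | (3aR,6S,7aR)-6-hydroxy-4,4,7a-trimethyloctahydro-1H-inden-1-one (hydroxyl axial, cis to the 7a-methyl) | O=C1CC[C@@H]2C(C)(C)C[C@H](O)C[C@@]12C | intermediate
14 | dibromomethane | BrCBr | starting material
15 | dilithium (3aR,6S,7aR)-1-(dibromomethyl)-4,4,7a-trimethyloctahydro-1H-indene-1,6-bis(olate), both C1 epimers | [Li]OC1(C(Br)Br)CC[C@@H]2C(C)(C)C[C@H](O[Li])C[C@@]12C | intermediate
16 | dilithium (4aR,7S,8aR)-5,5,8a-trimethyl-3,4,4a,5,6,7,8,8a-octahydronaphthalene-2,7-bis(olate) (C8–C9 enolate) | [Li]OC1=C[C@]2(C)C[C@@H](O[Li])CC(C)(C)[C@H]2CC1 | intermediate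
17 | methyl (3S)-5-[(1R,4aR,7S,8aR)-7-hydroxy-5,5,8a-trimethyl-2-oxodecahydronaphthalen-1-yl]-3-methylpentanoate | O=C1CC[C@@H]2C(C)(C)C[C@H](O)C[C@@]2(C)[C@H]1CC[C@H](C)CC(=O)OC | intermediate
18 | methyl (3S)-5-[(1S,4aR,7S,8aR)-7-hydroxy-5,5,8a-trimethyl-2-methylidenedecahydronaphthalen-1-yl]-3-methylpentanoate | C=C1CC[C@@H]2C(C)(C)C[C@H](O)C[C@@]2(C)[C@H]1CC[C@H](C)CC(=O)OC | intermediate
19 | 3-methylbutanoyl chloride (isovaleryl chloride) | CC(C)CC(Cl)=O | starting material
20 | methyl (3S)-3-methyl-5-[(1S,4aR,7S,8aR)-5,5,8a-trimethyl-2-methylidene-7-(3-methylbutanoyloxy)decahydronaphthalen-1-yl]pentanoate | C=C1CC[C@@H]2C(C)(C)C[C@H](OC(=O)CC(C)C)C[C@@]2(C)[C@H]1CC[C@H](C)CC(=O)OC | intermediate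
21 | (3S)-3-methyl-5-[(1S,4aR,7S,8aR)-5,5,8a-trimethyl-2-methylidene-7-(3-methylbutanoyloxy)decahydronaphthalen-1-yl]pentanoic acid | C=C1CC[C@@H]2C(C)(C)C[C@H](OC(=O)CC(C)C)C[C@@]2(C)[C@H]1CC[C@H](C)CC(=O)O | target

Total step count: 10. Longest linear sequence: 8 steps (steps 3–10); the two-step side-chain branch (steps 1–2) joins at step 7.

**Steps most likely to fail**

Step 7. The C-alkylation of the hindered dianionic enolate by an unactivated primary iodide may be slow, so that proton transfer to the product, leakage to the C7 enolate and epimerisation at C9 compete. The fallback replaces the SN2 alkylation by an aldol addition followed by radical deoxygenation; it sets out from 5 and 13 and returns at 17. Kornblum oxidation of 5 (DMSO, NaHCO3, 110 °C) should give methyl (S)-3-methyl-5-oxopentanoate F1. Compound 13 is ring-expanded exactly as in step 7, and enolate 16 is quenched at −78 °C with F1, which should add to C9 on the same face, anti to the C10 methyl. This gives methyl (3S)-5-hydroxy-5-[(4aR,7S,8aR)-7-hydroxy-5,5,8a-trimethyl-2-oxodecahydronaphthalen-1-yl]-3-methylpentanoate F2 (chain anti to the 8a-methyl, carbinol epimers). Thioacylation of the unhindered side-chain hydroxyl (PhOC(S)Cl, pyridine, DMAP, 0 °C) should give methyl (3S)-5-[(4aR,7S,8aR)-7-hydroxy-5,5,8a-trimethyl-2-oxodecahydronaphthalen-1-yl]-3-methyl-5-(phenoxycarbonothioyloxy)pentanoate F3. Barton–McCombie reduction (Bu3SnH, AIBN, PhMe, 80 °C) then removes the C11 oxygen and gives 17.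

Step 5. The enol–ene closure needs 300 °C, where thermal degradation or aldol self-condensation of the 1,4-diketone may outrun the cyclisation. The fallback builds ring A by olefin acylation and conjugate methylation; it sets out from 6 (with 7) and returns at 12. The copper-catalysed addition of step 3 is run with tert-butyl bromoacetate as the trap and should give tert-butyl 2-[(1R,5R)-1-methyl-2-oxo-5-(prop-1-en-2-yl)cyclopentyl]acetate F4. CF3CO2H followed by (CF3CO)2O (CH2Cl2, 0 °C → rt) cleaves the ester and cyclises the mixed anhydride onto the isopropenyl group, giving the enone (3aR,7aR)-4,7a-dimethyl-3,3a,7,7a-tetrahydro-1H-indene-1,6(2H)-dione F5. Me2CuLi (Et2O, −20 °C) then adds the second C4 methyl and gives 12.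

Step 3. The alkenyl Grignard reagent may add with poor enantiofacial selectivity or in the 1,2-sense under copper catalysis. The fallback uses rhodium catalysis and a separate enolate generation; it sets out from 6 and returns at 10. Addition of potassium isopropenyltrifluoroborate catalysed by [Rh(cod)2]BF4 and BINAP (the enantiomer that gives the required centre; toluene/H2O, 100 °C) should give (3S)-2-methyl-3-(prop-1-en-2-yl)cyclopentan-1-one F6 (C2 epimers). Thermodynamic silylation (Me3SiCl, NaI, Et3N, MeCN) should give the tetrasubstituted enol ether trimethyl{[(3R)-2-methyl-3-(prop-1-en-2-yl)cyclopent-1-en-1-yl]oxy}silane F7. MeLi (THF, 0 °C) followed by 8 (HMPA, −78 °C) allylates C2 anti to the isopropenyl group and gives 10.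

Further compounds
F1 | step 7 | methyl (S)-3-methyl-5-oxopentanoate | COC(=O)C[C@@H](C)CC=O
F2 | step 7 | methyl (3S)-5-hydroxy-5-[(4aR,7S,8aR)-7-hydroxy-5,5,8a-trimethyl-2-oxodecahydronaphthalen-1-yl]-3-methylpentanoate (chain anti to the 8a-methyl, carbinol epimers) | O=C1CC[C@@H]2C(C)(C)C[C@H](O)C[C@@]2(C)[C@H]1C(O)C[C@H](C)CC(=O)OC
F3 | step 7 | methyl (3S)-5-[(4aR,7S,8aR)-7-hydroxy-5,5,8a-trimethyl-2-oxodecahydronaphthalen-1-yl]-3-methyl-5-(phenoxycarbonothioyloxy)pentanoate | O=C1CC[C@@H]2C(C)(C)C[C@H](O)C[C@@]2(C)[C@H]1C(OC(=S)Oc1ccccc1)C[C@H](C)CC(=O)OC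
F4 | step 5 | tert-butyl 2-[(1R,5R)-1-methyl-2-oxo-5-(prop-1-en-2-yl)cyclopentyl]acetate | O=C1CC[C@H](C(C)=C)[C@@]1(C)CC(=O)OC(C)(C)C
F5 | step 5 | (3aR,7aR)-4,7a-dimethyl-3,3a,7,7a-tetrahydro-1H-indene-1,6(2H)-dione | O=C1CC[C@@H]2C(C)=CC(=O)C[C@@]12C
F6 | step 3 | (3S)-2-methyl-3-(prop-1-en-2-yl)cyclopentan-1-one (C2 epimers) | O=C1CC[C@H](C(C)=C)C1C
F7 | step 3 | trimethyl{[(3R)-2-methyl-3-(prop-1-en-2-yl)cyclopent-1-en-1-yl]oxy}silane | C[Si](C)(C)OC1=C(C)[C@@H](C(C)=C)CC1
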